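**Plan**

- Retrosynthesis: the quinone is traced back to a 2,3,5-trimethoxy-4-methylphenyl ring. The C3–O bond of the angelate is then cut with 1,3-allylic transposition, followed by the aryl–C2 bond and the C3–C4 bond between a propargyl alcohol unit and a prenyl unit.
- Enabling feature: the ester oxygen sits on C3, a stereocentre allylic to the exo-methylene C1=C2, and C2 carries the six-membered carbocycle. A primary (Z)-allylic trichloroacetimidate with its alkene at C2=C3 therefore delivers the C–O bond, the stereocentre and the exo-methylene in one SN2′ event.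
- Forward: an aryl bromide (three steps from 2,4-dimethoxy-3-methylbenzaldehyde) and an (E)-2-stannyl dienol (two steps from propargyl alcohol and prenyl bromide) are joined by Stille coupling. Imidate formation, asymmetric SN2′ esterification with angelic acid and oxidation with (NH4)2Ce(NO3)6 complete the route. No ring is formed; the six-membered ring is present from the start.
- Stereochemistry: C3 (S) is set by the chiral palladacycle in the esterification. The Z geometry of the imidate comes from syn-hydrostannation and stereoretentive coupling. The Z geometry of the angelate arrives with angelic acid.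

Key step: step 8

Assumption: the sense of induction established for 3-monosubstituted (Z)-imidates, where the (Rp,S) palladacycle leads to the (R)-ester, is taken to hold for the 2-aryl substrate, whose C3 has the same priority order. The (Sp,R) antipode is therefore used; the (Rp,S) complex would replace it if the sense proved reversed.

**Route**

Step 1
Reactants: 1 2,4-dimethoxy-3-methylbenzaldehyde
Product: 3 2,4-dimethoxy-3-methylphenol, via aryl formate 2 (not isolated)
Conditions: mCPBA, CH2Cl2, 0 °C to rt; then K2CO3 (cat.), MeOH, rt
Reagents that add atoms: mCPBA, O=C(OO)c1cccc(Cl)c1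
Why: Baeyer–Villiger (Dakin-type) oxidation, in which the electron-rich aryl group with ortho and para methoxy donors migrates in preference to hydride, and the aryl formate so formed is cleaved by base-catalysed methanolysis.

Step 2
Reactants: 3 2,4-dimethoxy-3-methylphenol
Product: 4 6-bromo-2,4-dimethoxy-3-methylphenol
Conditions: NBS (1.0 equiv), i-Pr2NH (10 mol %), CH2Cl2, 0 °C
Reagents that add atoms: NBS, O=C1CCC(=O)N1Br
Why: Amine-mediated ortho-selective electrophilic bromination of a phenol, in which the N-bromoamine formed in situ is hydrogen-bonded to the phenolic OH and should deliver bromine to C6, the only free ortho position, rather than to C5, which is activated only by methoxy groups.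

Step 3
Reactants: 4 6-bromo-2,4-dimethoxy-3-methylphenol
Product: 5 1-bromo-2,3,5-trimethoxy-4-methylbenzene
Conditions: MeI, K2CO3, acetone, reflux
Reagents that add atoms: iodomethane, CI
Why: Williamson ether synthesis on a phenoxide, which is routine for ortho-substituted phenols and leaves the aryl bromide untouched.

Step 4
Reactants: 6 propargyl alcohol; 7 prenyl bromide
Product: 8 6-methylhept-5-en-2-yn-1-ol
Conditions: CuI (10 mol %), K2CO3, n-Bu4NI (cat.), DMF, rt
Reagents that add atoms: none
Why: Copper-catalysed alkynyl–allyl coupling, in which the copper acetylide formed in situ displaces bromide at the unhindered primary carbon of prenyl bromide (SN2 rather than SN2′) to give the skipped enyne, the free hydroxyl being tolerated under carbonate conditions.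

Step 5
Reactants: 8 6-methylhept-5-en-2-yn-1-ol
Product: 9 (E)-6-methyl-2-(tributylstannyl)hepta-2,5-dien-1-ol
Conditions: n-Bu3SnH (1.2 equiv), PdCl2(PPh3)2 (2 mol %), THF, 0 °C to rt
Reagents that add atoms: tributyltin hydride, CCCC[SnH](CCCC)CCCC
Why: Palladium-catalysed hydrostannation, in which zerovalent palladium generated from PdCl2(PPh3)2 by the stannane adds Sn–H syn across the alkyne with tin directed to the carbon proximal to the propargylic hydroxyl, so that H and Sn end up cis; the trisubstituted alkene is inert and the minor distal regioisomer is removed by chromatography.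

Step 6
Reactants: 9 (E)-6-methyl-2-(tributylstannyl)hepta-2,5-dien-1-ol; 5 1-bromo-2,3,5-trimethoxy-4-methylbenzene
Product: 10 (Z)-6-methyl-2-(2,3,5-trimethoxy-4-methylphenyl)hepta-2,5-dien-1-ol
Conditions: Pd(P(t-Bu)3)2 (5 mol %), CuI (10 mol %), CsF (2 equiv), DMF, 45 °C
Reagents that add atoms: none
Why: Stille coupling with retention of alkene geometry, in which the bulky electron-rich phosphine promotes oxidative addition of the electron-rich aryl bromide to zerovalent palladium and CuI with CsF accelerates transmetalation of the hindered α-substituted alkenylstannane, the free allylic alcohol being tolerated.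

Step 7
Reactants: 10 (Z)-6-methyl-2-(2,3,5-trimethoxy-4-methylphenyl)hepta-2,5-dien-1-ol
Product: 11 (Z)-6-methyl-2-(2,3,5-trimethoxy-4-methylphenyl)hepta-2,5-dien-1-yl 2,2,2-trichloroacetimidate
Conditions: Cl3CCN (1.5 equiv), DBU (10 mol %), CH2Cl2, 0 °C
Reagents that add atoms: trichloroacetonitrile, N#CC(Cl)(Cl)Cl
Why: Base-catalysed addition of the primary alkoxide to the nitrile (trichloroacetimidate formation), which at 0 °C with catalytic DBU should cause neither [3,3]-rearrangement nor migration of the skipped diene.

Step 8
Reactants: 11 (Z)-6-methyl-2-(2,3,5-trimethoxy-4-methylphenyl)hepta-2,5-dien-1-yl 2,2,2-trichloroacetimidate; 12 angelic acid ((Z)-2-methylbut-2-enoic acid)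
Product: 13 (S)-6-methyl-2-(2,3,5-trimethoxy-4-methylphenyl)hepta-1,5-dien-3-yl (Z)-2-methylbut-2-enoate
Conditions: 12 (3 equiv), di-μ-acetato-bis[(η5-(R)-(pS)-2-(4-isopropyl-4,5-dihydrooxazol-2-yl)cyclopentadienyl-1-C,3′-N)(η4-tetraphenylcyclobutadiene)cobalt]dipalladium (5 mol %), CH2Cl2, 23 °C
Reagents that add atoms: none
Why: Proposed new method: the imidate nitrogen binds divalent palladium and holds the C2=C3 alkene on the metal; angelate then attacks C3 anti to palladium to give a transient six-membered C,N-palladacycle with the metal on C2, and syn-deoxypalladation expels trichloroacetamide and forms the C1=C2 exo-methylene. The closest known reaction is the enantioselective SN2′ esterification of (Z)-3-monosubstituted allylic trichloroacetimidates with carboxylic acids under this type of catalyst; the extension is the 2-aryl group, which makes the alkene trisubstituted and the palladated carbon tertiary and benzylic, and is met here with a higher catalyst loading and an aryl ring that lies cis to H and is twisted out of the alkene plane by its ortho methoxy group. No ring is closed in the product. The new stereocentre C3 is under catalyst control: the planar-chiral palladacycle selects one face of the geometrically pure Z alkene and, since the nucleophile enters anti to the face-bound metal, this fixes C3 as S. The step needs branched over linear substitution, secured by the N-chelate that allows palladium only on C2, and esterification over [3,3]-rearrangement, secured by the excess of acid. The Z geometry of the angelate is preserved because the acid acts only as an oxygen nucleophile and is never converted into an activated acyl species, and the remote prenyl alkene has no anchoring group and should not compete.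

Step 9
Reactants: 13 (S)-6-methyl-2-(2,3,5-trimethoxy-4-methylphenyl)hepta-1,5-dien-3-yl (Z)-2-methylbut-2-enoate
Product: 14 (S)-2-(5-methoxy-4-methyl-3,6-dioxocyclohexa-1,4-dien-1-yl)-6-methylhepta-1,5-dien-3-yl (Z)-2-methylbut-2-enoate
Conditions: (NH4)2Ce(NO3)6 (2.5 equiv), MeCN/H2O 2:1, 0 °C, 15 min
Reagents that add atoms: water, O
Why: Oxidative demethylation by tetravalent cerium, in which the arene radical cation takes up water at the two para methoxy-bearing carbons (C2 and C5 of the ring) and loses methanol to give the 1,4-benzoquinone in preference to the ortho-quinone, the short contact at 0 °C sparing the alkenes, the angelate and the allylic stereocentre.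

**Compound list**

1 | 2,4-dimethoxy-3-methylbenzaldehyde | O=Cc1ccc(OC)c(C)c1OC | starting material
2 | 2,4-dimethoxy-3-methylphenyl formate | O=COc1ccc(OC)c(C)c1OC | intermediate
3 | 2,4-dimethoxy-3-methylphenol | Oc1ccc(OC)c(C)c1OC | intermediate
4 | 6-bromo-2,4-dimethoxy-3-methylphenol | Oc1c(Br)cc(OC)c(C)c1OC | intermediate
5 | 1-bromo-2,3,5-trimethoxy-4-methylbenzene | COc1c(Br)cc(OC)c(C)c1OC | intermediate
6 | propargyl alcohol | C#CCO | starting material
7 | prenyl bromide (1-bromo-3-methylbut-2-ene) | CC(C)=CCBr | starting material
8 | 6-methylhept-5-en-2-yn-1-ol | OCC#CCC=C(C)C | intermediate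
9 | (E)-6-methyl-2-(tributylstannyl)hepta-2,5-dien-1-ol | OC/C(=C\CC=C(C)C)[Sn](CCCC)(CCCC)CCCC | intermediate
10 | (Z)-6-methyl-2-(2,3,5-trimethoxy-4-methylphenyl)hepta-2,5-dien-1-ol | OC/C(=C\CC=C(C)C)c1cc(OC)c(C)c(OC)c1OC | intermediate
11 | (Z)-6-methyl-2-(2,3,5-trimethoxy-4-methylphenyl)hepta-2,5-dien-1-yl 2,2,2-trichloroacetimidate | N=C(OC/C(=C\CC=C(C)C)c1cc(OC)c(C)c(OC)c1OC)C(Cl)(Cl)Cl | intermediate
12 | angelic acid, (Z)-2-methylbut-2-enoic acid | OC(=O)/C(C)=C\C | starting material
13 | (S)-6-methyl-2-(2,3,5-trimethoxy-4-methylphenyl)hepta-1,5-dien-3-yl (Z)-2-methylbut-2-enoate | C=C(c1cc(OC)c(C)c(OC)c1OC)[C@H](CC=C(C)C)OC(=O)/C(C)=C\C | intermediate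
14 | (S)-2-(5-methoxy-4-methyl-3,6-dioxocyclohexa-1,4-dien-1-yl)-6-methylhepta-1,5-dien-3-yl (Z)-2-methylbut-2-enoate | C=C(C1=CC(=O)C(C)=C(OC)C1=O)[C@H](CC=C(C)C)OC(=O)/C(C)=C\C | target

**Step count**

Total steps: 9. Longest linear sequence: 7 steps (steps 1, 2, 3, 6, 7, 8, 9, from 1 to 14).

**Steps most likely to fail**

Step 8. The trisubstituted 2-aryl alkene may bind the palladacycle too weakly or resist oxypalladation at a carbon that leaves the metal on a tertiary benzylic centre. The imidate would then drift into [3,3]-rearrangement or unselective acid-promoted substitution, or the face selection could be poor. The fallback sets out from 10 and returns at 13: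
- Sharpless asymmetric epoxidation of 10 (Ti(O-i-Pr)4, D-(−)-diethyl tartrate, t-BuOOH, 4 Å molecular sieves, CH2Cl2, −20 °C) should deliver oxygen to the face that makes C3 S. It gives [(2R,3S)-3-(3-methylbut-2-en-1-yl)-2-(2,3,5-trimethoxy-4-methylphenyl)oxiran-2-yl]methanol F1, the homoallylic prenyl alkene being left alone.
- Iodination with I2, PPh3 and imidazole in CH2Cl2 at 0 °C gives (2S,3S)-2-(iodomethyl)-3-(3-methylbut-2-en-1-yl)-2-(2,3,5-trimethoxy-4-methylphenyl)oxirane F2.
- Zinc dust in ethanol at 60 °C effects reductive opening with 1,3-transposition. The C3–O bond is untouched, and the product is (S)-6-methyl-2-(2,3,5-trimethoxy-4-methylphenyl)hepta-1,5-dien-3-ol F3.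
- Angelic acid 12 is converted with 2,4,6-trichlorobenzoyl chloride and Et3N in toluene into (Z)-2-methylbut-2-enoic 2,4,6-trichlorobenzoic anhydride F4. This acylates F3 at 80 °C without a nucleophilic amine catalyst, so that isomerisation to the tiglate is avoided, and gives 13.

Step 2. Bromination may lack regiocontrol, with attack at C5 (ortho and para to methoxy groups) or double bromination competing with delivery to C6. The fallback sets out from 3 and returns at 4:
- 3 is protected with MOMCl and i-Pr2NEt in CH2Cl2 as 1-(methoxymethoxy)-2,4-dimethoxy-3-methylbenzene F5.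
- Directed ortho-metalation (n-BuLi, TMEDA, THF, 0 °C), governed by the stronger acetal director, gives [2-(methoxymethoxy)-3,5-dimethoxy-4-methylphenyl]lithium F6.
- Quenching with BrCCl2CCl2Br at −78 °C gives 1-bromo-2-(methoxymethoxy)-3,5-dimethoxy-4-methylbenzene F7.
- HCl in MeOH at rt removes the acetal and gives 4.

Step 6. Transmetalation of the hindered α-substituted alkenylstannane onto an electron-rich, ortho-substituted arylpalladium species may be slow, so that protodestannylation, homocoupling or cine substitution take over. The fallback reverses the polarity, sets out from 9 and 5 and returns at 10: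
- Iododestannylation of 9 with I2 in CH2Cl2 at 0 °C, with retention of geometry, gives (E)-2-iodo-6-methylhepta-2,5-dien-1-ol F8.
- Miyaura borylation of 5 (B2pin2, PdCl2(dppf), KOAc, dioxane, 80 °C) gives 4,4,5,5-tetramethyl-2-(2,3,5-trimethoxy-4-methylphenyl)-1,3,2-dioxaborolane F9.
- Suzuki–Miyaura coupling of F8 with F9 (Pd(OAc)2, SPhos, K3PO4, THF/H2O, 40 °C) gives 10.

**Further compounds**

F1 | step 8 | [(2R,3S)-3-(3-methylbut-2-en-1-yl)-2-(2,3,5-trimethoxy-4-methylphenyl)oxiran-2-yl]methanol | OC[C@@]1(c2cc(OC)c(C)c(OC)c2OC)O[C@H]1CC=C(C)C
F2 | step 8 | (2S,3S)-2-(iodomethyl)-3-(3-methylbut-2-en-1-yl)-2-(2,3,5-trimethoxy-4-methylphenyl)oxirane | IC[C@@]1(c2cc(OC)c(C)c(OC)c2OC)O[C@H]1CC=C(C)C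
F3 | step 8 | (S)-6-methyl-2-(2,3,5-trimethoxy-4-methylphenyl)hepta-1,5-dien-3-ol | C=C(c1cc(OC)c(C)c(OC)c1OC)[C@H](CC=C(C)C)O
F4 | step 8 | (Z)-2-methylbut-2-enoic 2,4,6-trichlorobenzoic anhydride | C/C=C(/C)C(=O)OC(=O)c1c(Cl)cc(Cl)cc1Cl
F5 | step 2 | 1-(methoxymethoxy)-2,4-dimethoxy-3-methylbenzene | COCOc1ccc(OC)c(C)c1OC
F6 | step 2 | [2-(methoxymethoxy)-3,5-dimethoxy-4-methylphenyl]lithium | [Li]c1cc(OC)c(C)c(OC)c1OCOC
F7 | step 2 | 1-bromo-2-(methoxymethoxy)-3,5-dimethoxy-4-methylbenzene | COCOc1c(Br)cc(OC)c(C)c1OC
F8 | step 6 | (E)-2-iodo-6-methylhepta-2,5-dien-1-ol | OC/C(I)=C\CC=C(C)C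
F9 | step 6 | 4,4,5,5-tetramethyl-2-(2,3,5-trimethoxy-4-methylphenyl)-1,3,2-dioxaborolane | COc1c(B2OC(C)(C)C(C)(C)O2)cc(OC)c(C)c1OC
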